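**Strategy.** The target, 5-hydroxy-3,6,7,8,2′,5′-hexamethoxyflavone, is cut at ring C: the C4 carbonyl lies between aromatic C4a of ring A and the C3=C2 unit, and O1 is a phenolic oxygen on C8a. Ring C is therefore assembled from three pieces in one palladium-mediated operation that forms C4a–C4, C4–C3 and O1–C2: a fully substituted ortho-iodophenol (iodine at the future C4a, hydroxyl at the future C8a, four methoxy groups), carbon monoxide as C4, and 2,5-dimethoxyphenylacetylene as C3, C2 and ring B. The resulting C3-unsubstituted hexamethoxyflavone is then hydroxylated and methylated at C3, and the C5 methyl ether, peri to the carbonyl, is cleaved last.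

Key step: step 7

Remark: the target has no stereogenic element, so there is no enantiomer to select. The only stereocentres on the route sit in a transient racemic epoxide and are erased in the step that creates them. Ring positions follow flavone numbering (O1, C2–C4, C4a, C5–C8, C8a; ring B primed).

Step 1
Reactants: 1 2,3,4-trimethoxybenzaldehyde
Product: 3 2,3,4-trimethoxyphenol, via 2,3,4-trimethoxyphenyl formate 2 (not isolated)
Conditions: 30% aq. H2O2 (1.3 equiv), cat. H2SO4, MeOH, rt
Reagents that add atoms: hydrogen peroxide OO
Why: Acid-catalysed Dakin oxidation, in which hydrogen peroxide adds to the aldehyde, the electron-rich ortho-methoxyaryl group migrates to oxygen (Baeyer–Villiger type) and the formate 2 is methanolysed in the same pot.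

Step 2
Reactants: 3 2,3,4-trimethoxyphenol
Product: 4 1,2,3,4-tetramethoxybenzene
Conditions: MeI (1.5 equiv), K2CO3, acetone, reflux
Reagents that add atoms: iodomethane CI
Why: Williamson ether synthesis, an SN2 methylation of the phenoxide, which is the only nucleophilic site in the molecule.

Step 3
Reactants: 4 1,2,3,4-tetramethoxybenzene
Product: 6 2,3,4,5-tetramethoxybenzaldehyde, via aryliminium chloride 5 (not isolated)
Conditions: POCl3 (2 equiv), DMF, 0 → 80 °C; then ice-water
Reagents that add atoms: N,N-dimethylformamide CN(C)C=O; water O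
Why: Vilsmeier–Haack formylation, in which the chloroiminium electrophile attacks one of the two symmetry-equivalent free positions of the electron-rich arene, the iminium group of 5 blocks a second attack, and water releases the aldehyde.

Step 4
Reactants: 6 2,3,4,5-tetramethoxybenzaldehyde
Product: 8 2,3,4,5-tetramethoxyphenol, via 2,3,4,5-tetramethoxyphenyl formate 7 (not isolated)
Conditions: 30% aq. H2O2 (1.3 equiv), cat. H2SO4, MeOH, rt
Reagents that add atoms: hydrogen peroxide OO
Why: Second acid-catalysed Dakin oxidation, again driven by migration of the ortho-methoxy-substituted electron-rich aryl group to peroxide oxygen, with methanolysis of formate 7 in the pot.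

Step 5
Reactants: 8 2,3,4,5-tetramethoxyphenol
Product: 9 2-iodo-3,4,5,6-tetramethoxyphenol
Conditions: NIS (1.05 equiv), MeCN, 0 °C, dark
Reagents that add atoms: N-iodosuccinimide O=C1CCC(=O)N1I
Why: Electrophilic aromatic iodination, whose regiochemistry is forced because the only unsubstituted ring carbon is ortho to the hydroxyl group, while the mild iodonium source at low temperature limits oxidation of the electron-rich phenol.

Step 6
Reactants: 10 2,5-dimethoxybenzaldehyde
Product: 11 2-ethynyl-1,4-dimethoxybenzene
Conditions: dimethyl (1-diazo-2-oxopropyl)phosphonate (1.2 equiv), K2CO3 (2 equiv), MeOH, rt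
Reagents that add atoms: dimethyl (1-diazo-2-oxopropyl)phosphonate CC(=O)C(=[N+]=[N-])P(=O)(OC)OC
Why: Ohira–Bestmann variant of the Seyferth–Gilbert homologation, in which the diazomethylphosphonate anion released by methanolysis adds to the non-enolisable aldehyde in a Horner–Wadsworth–Emmons manner and loss of nitrogen with 1,2-hydride shift gives the terminal alkyne.

Step 7
Reactants: 9 2-iodo-3,4,5,6-tetramethoxyphenol; 11 2-ethynyl-1,4-dimethoxybenzene (1.3 equiv); 12 carbon monoxide
Product: 15 2-(2,5-dimethoxyphenyl)-5,6,7,8-tetramethoxy-4H-chromen-4-one, via ortho-hydroxyaryl ynone 13 (not isolated), via diethylamino enone 14 (not isolated)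
Conditions: PdCl2(dppf) (5 mol %), CO (20 bar), Et2NH (solvent), 120 °C, autoclave, no copper
Reagents that add atoms: carbon monoxide [C-]#[O+] (the numbered reactant 12; no further reagent adds atoms)
Why: Pd(0) adds oxidatively to the C–I bond of 9, CO inserts to give an aroylpalladium species, the alkyne 11 is deprotonated by diethylamine and transferred to palladium, and reductive elimination forms C4a–C4 and C4–C3 in ynone 13; diethylamine then adds to the ynone to give the β-amino enone 14, whose β-carbon is attacked by the neighbouring phenol oxygen, and loss of diethylamine forms O1–C2. The closest known reaction type is the palladium-catalysed carbonylative annulation of ortho-iodophenols with terminal alkynes under CO in a secondary amine, which gives flavones. The pyranone ring closes as a formal 6-endo-dig oxa-Michael cyclisation, in practice a 6-endo-trig addition–elimination on 14. No stereocentre is formed. The step needs carbonylative coupling to beat direct alkynylation, which CO pressure, the absence of copper and the two ortho substituents flanking the aryl–palladium bond favour, and it needs six-membered closure to beat five-membered (aurone) closure, which is secured because the amine adduct 14 leaves C2 as the only electrophilic carbon within reach of the phenol. Regiochemistry is fixed by the substrate, since iodine and hydroxyl sit on adjacent carbons of a ring that has no other free position.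

Step 8
Reactants: 15 2-(2,5-dimethoxyphenyl)-5,6,7,8-tetramethoxy-4H-chromen-4-one
Product: 17 2-(2,5-dimethoxyphenyl)-3-hydroxy-5,6,7,8-tetramethoxy-4H-chromen-4-one, via flavone 2,3-epoxide 16 (not isolated)
Conditions: DMDO (ca. 0.08 M in acetone, 3 equiv), CH2Cl2, 0 °C → rt; then cat. p-TsOH, CH2Cl2, rt
Reagents that add atoms: dimethyldioxirane CC1(C)OO1
Why: Dioxirane epoxidation of the enol-ether-like C2=C3 bond gives the racemic cis-fused epoxide 16, which under acid opens at C2 to a cation stabilised by O1 and the aryl group and loses H3 to give the flavonol (known flavone-to-flavonol oxidation), so both transient stereocentres are erased.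

Step 9
Reactants: 17 2-(2,5-dimethoxyphenyl)-3-hydroxy-5,6,7,8-tetramethoxy-4H-chromen-4-one
Product: 18 2-(2,5-dimethoxyphenyl)-3,5,6,7,8-pentamethoxy-4H-chromen-4-one
Conditions: MeI (2 equiv), K2CO3, acetone, reflux
Reagents that add atoms: iodomethane CI
Why: Williamson methylation of the only free hydroxyl group, the C3 enol.

Step 10
Reactants: 18 2-(2,5-dimethoxyphenyl)-3,5,6,7,8-pentamethoxy-4H-chromen-4-one
Product: 20 Grantioidinin (2-(2,5-dimethoxyphenyl)-5-hydroxy-3,6,7,8-tetramethoxy-4H-chromen-4-one), via dichloroboryl chelate 19 (not isolated)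
Conditions: BCl3 (1.0 M in CH2Cl2, 1.2 equiv), CH2Cl2, −78 → 0 °C; then H2O
Reagents that add atoms: none
Why: Chelation-controlled Lewis-acid ether cleavage, in which boron trichloride bridges the C4 carbonyl oxygen and the peri C5 methoxy oxygen in a six-membered chelate, chloride removes that methyl group to give 19, and water frees the hydrogen-bonded C5 phenol, while the C3 ether (only a five-membered chelate possible) and the other aryl ethers should survive a small excess of reagent at low temperature.

**Compound list**

1 | 2,3,4-trimethoxybenzaldehyde | COc1ccc(C=O)c(OC)c1OC | starting material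
2 | 2,3,4-trimethoxyphenyl formate (formed in the flask) | COc1ccc(OC=O)c(OC)c1OC | intermediate
3 | 2,3,4-trimethoxyphenol | COc1ccc(O)c(OC)c1OC | intermediate
4 | 1,2,3,4-tetramethoxybenzene | COc1ccc(OC)c(OC)c1OC | intermediate
5 | N,N-dimethyl-1-(2,3,4,5-tetramethoxyphenyl)methaniminium chloride (formed in the flask) | C[N+](C)=Cc1cc(OC)c(OC)c(OC)c1OC.[Cl-] | intermediate
6 | 2,3,4,5-tetramethoxybenzaldehyde | COc1cc(C=O)c(OC)c(OC)c1OC | intermediate
7 | 2,3,4,5-tetramethoxyphenyl formate (formed in the flask) | COc1cc(OC=O)c(OC)c(OC)c1OC | intermediate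
8 | 2,3,4,5-tetramethoxyphenol | COc1cc(O)c(OC)c(OC)c1OC | intermediate
9 | 2-iodo-3,4,5,6-tetramethoxyphenol | COc1c(O)c(I)c(OC)c(OC)c1OC | intermediate
10 | 2,5-dimethoxybenzaldehyde | COc1ccc(OC)c(C=O)c1 | starting material
11 | 2-ethynyl-1,4-dimethoxybenzene | C#Cc1cc(OC)ccc1OC | intermediate
12 | carbon monoxide | [C-]#[O+] | starting material
13 | 3-(2,5-dimethoxyphenyl)-1-(2-hydroxy-3,4,5,6-tetramethoxyphenyl)prop-2-yn-1-one (formed in the flask) | COc1ccc(OC)c(C#CC(=O)c2c(O)c(OC)c(OC)c(OC)c2OC)c1 | intermediate
14 | (E)-3-(diethylamino)-3-(2,5-dimethoxyphenyl)-1-(2-hydroxy-3,4,5,6-tetramethoxyphenyl)prop-2-en-1-one (formed in the flask; geometry lost on ring closure) | CCN(CC)/C(c1cc(OC)ccc1OC)=C/C(=O)c1c(O)c(OC)c(OC)c(OC)c1OC | intermediate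
15 | 2-(2,5-dimethoxyphenyl)-5,6,7,8-tetramethoxy-4H-chromen-4-one | COc1ccc(OC)c(-c2cc(=O)c3c(OC)c(OC)c(OC)c(OC)c3o2)c1 | intermediate
16 | cis-2,3-epoxy-2-(2,5-dimethoxyphenyl)-5,6,7,8-tetramethoxychroman-4-one (formed in the flask; racemic, one enantiomer drawn) | O=C1c2c(OC)c(OC)c(OC)c(OC)c2O[C@]3(c2cc(OC)ccc2OC)O[C@H]13 | intermediate
17 | 2-(2,5-dimethoxyphenyl)-3-hydroxy-5,6,7,8-tetramethoxy-4H-chromen-4-one | COc1ccc(OC)c(-c2oc3c(OC)c(OC)c(OC)c(OC)c3c(=O)c2O)c1 | intermediate
18 | 2-(2,5-dimethoxyphenyl)-3,5,6,7,8-pentamethoxy-4H-chromen-4-one | COc1ccc(OC)c(-c2oc3c(OC)c(OC)c(OC)c(OC)c3c(=O)c2OC)c1 | intermediate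
19 | 5-O-dichloroboryl derivative of the 5-demethylated flavone, chelated to the C4 carbonyl (formed in the flask) | COc1ccc(OC)c(-c2oc3c(OC)c(OC)c(OC)c(OB(Cl)Cl)c3c(=O)c2OC)c1 | intermediate
20 | Grantioidinin, 2-(2,5-dimethoxyphenyl)-5-hydroxy-3,6,7,8-tetramethoxy-4H-chromen-4-one (achiral) | COc1ccc(OC)c(-c2oc3c(OC)c(OC)c(OC)c(O)c3c(=O)c2OC)c1 | target

**Step count.** Total: 10 steps. Longest linear sequence: 9 steps (steps 1–5 and 7–10, from 2,3,4-trimethoxybenzaldehyde); the alkyne branch is one step (step 6).

**Steps most likely to fail**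

Risk 1 (step 7). Alkynyl transfer to the hindered, electron-rich aroylpalladium centre may be too slow. Direct non-carbonylative alkynylation, capture of the acyl group by diethylamine, or five-membered closure could then take over. The fallback builds ring C by the chalcone route. It sets out from phenol 8. Friedel–Crafts acetylation at its only free position (AcOH, BF3·OEt2, 80 °C) would give 1-(2-hydroxy-3,4,5,6-tetramethoxyphenyl)ethan-1-one F1. Claisen–Schmidt condensation with aldehyde 10 (KOH, EtOH, rt) would give (E)-3-(2,5-dimethoxyphenyl)-1-(2-hydroxy-3,4,5,6-tetramethoxyphenyl)prop-2-en-1-one F2. Oxidative cyclisation (cat. I2, DMSO, 130 °C) comes back to the route at flavone 15.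

Risk 2 (step 8). Epoxidation of the vinylogous-ester double bond may be sluggish, so that the excess dioxirane begins to oxidise the electron-rich aryl rings. The fallback replaces electrophilic oxidation by deprotonation, borylation and oxidation. It sets out from flavone 15. LDA (THF, −78 °C) would give [2-(2,5-dimethoxyphenyl)-5,6,7,8-tetramethoxy-4-oxo-4H-chromen-3-yl]lithium F3. Trimethyl borate would trap it as dimethyl [2-(2,5-dimethoxyphenyl)-5,6,7,8-tetramethoxy-4-oxo-4H-chromen-3-yl]boronate F4. Oxidation in the same flask (H2O2, AcOH, 0 °C → rt) comes back to the route at flavonol 17.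

Risk 3 (step 10). Demethylation may overrun, with the C3 methyl ether, which also flanks the carbonyl, cleaved alongside the C5 ether. The fallback reverses the order of events so that selectivity rests on O-methylation instead. It sets out from flavonol 17. BCl3 (2.5 equiv, CH2Cl2, 0 °C; then H2O) would cleave the C5 ether while C3 still carries a free hydroxyl, giving 2-(2,5-dimethoxyphenyl)-3,5-dihydroxy-6,7,8-trimethoxy-4H-chromen-4-one F5. One equivalent of MeI with K2CO3 (acetone, rt) would then methylate the more acidic, less strongly chelated C3 hydroxyl and leave the C5 hydroxyl untouched. This comes back to the route at target 20.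

**Further compounds**

F1 | step 7 | 1-(2-hydroxy-3,4,5,6-tetramethoxyphenyl)ethan-1-one | CC(=O)c1c(O)c(OC)c(OC)c(OC)c1OC
F2 | step 7 | (E)-3-(2,5-dimethoxyphenyl)-1-(2-hydroxy-3,4,5,6-tetramethoxyphenyl)prop-2-en-1-one | COc1ccc(OC)c(/C=C/C(=O)c2c(O)c(OC)c(OC)c(OC)c2OC)c1
F3 | step 8 | [2-(2,5-dimethoxyphenyl)-5,6,7,8-tetramethoxy-4-oxo-4H-chromen-3-yl]lithium | COc1ccc(OC)c(-c2oc3c(OC)c(OC)c(OC)c(OC)c3c(=O)c2[Li])c1
F4 | step 8 | dimethyl [2-(2,5-dimethoxyphenyl)-5,6,7,8-tetramethoxy-4-oxo-4H-chromen-3-yl]boronate | COc1ccc(OC)c(-c2oc3c(OC)c(OC)c(OC)c(OC)c3c(=O)c2B(OC)OC)c1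
F5 | step 10 | 2-(2,5-dimethoxyphenyl)-3,5-dihydroxy-6,7,8-trimethoxy-4H-chromen-4-one | COc1ccc(OC)c(-c2oc3c(OC)c(OC)c(OC)c(O)c3c(=O)c2O)c1
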